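**Plan**
- Numbering: chroman atoms are O1, C2, C3, C4, C4a, C5 to C8, C8a. On the naphthalene, C1' is bonded to C4, and C4' and C5' carry the methoxy groups.
- Retrosynthetic cuts, in order: the phenol ring (C4a, C5 to C8, C8a) is taken back to a cyclohexenone, then C4–C4a, then O1–C8a, then C4–C1'.
- Enabling feature: C4 is bonded to C1' of the electron-rich naphthalene, para to the C4' methoxy group, so a plain C4 methylene can be oxidised to a stabilised cation. C4a is the alpha carbon of an enol ether made from a 1,3-dione.
- Forward order: para-bromination of 1,8-dimethoxynaphthalene, Sonogashira coupling with (R)-but-3-yn-2-ol (C4–C1'), hydrogenation, condensation with cyclohexane-1,3-dione (O1–C8a), anodic closure of the dihydropyran ring (C4–C4a), aromatisation to the C5 phenol. Only the pyran ring is built.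
- Stereochemistry: C2 (R) is bought with the alkynol and its C–O bond is never broken. C4 (S) is set relative to C2 in the ring closure (2,4-trans).

Key step: step 5

Remark: 1,8-dimethoxynaphthalene, (R)-but-3-yn-2-ol and cyclohexane-1,3-dione are taken to be commercial. The target SMILES corresponds to (2R,4S), which is the 2,4-trans chroman.

Step 1
Reactants: 1 1,8-dimethoxynaphthalene
Product: 2 1-bromo-4,5-dimethoxynaphthalene
Conditions: NBS (1.0 equiv), MeCN, 0 °C to rt
Reagents that add atoms: N-bromosuccinimide, O=C1CCC(=O)N1Br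
Why: Electrophilic aromatic bromination in a polar solvent goes para to a methoxy group (the two para sites are equivalent), and one equivalent of NBS should stop at the monobromide.

Step 2
Reactants: 2 1-bromo-4,5-dimethoxynaphthalene; 3 (2R)-but-3-yn-2-ol
Product: 4 (2R)-4-(4,5-dimethoxynaphthalen-1-yl)but-3-yn-2-ol
Conditions: Pd(PhCN)2Cl2 (3 mol %), P(t-Bu)3 (6 mol %), CuI (2 mol %), i-Pr2NH (1.5 equiv), 1,4-dioxane, rt
Reagents that add atoms: none
Why: This is a Sonogashira coupling in which the bulky, electron-rich phosphine lets an electron-rich aryl bromide undergo oxidative addition at room temperature, the free propargylic alcohol is tolerated, and its stereocentre takes no part.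

Step 3
Reactants: 4 (2R)-4-(4,5-dimethoxynaphthalen-1-yl)but-3-yn-2-ol
Product: 5 (2R)-4-(4,5-dimethoxynaphthalen-1-yl)butan-2-ol
Conditions: H2 (1 atm), Pd/C (10 wt %), EtOAc, rt
Reagents that add atoms: none
Why: Heterogeneous catalytic hydrogenation of the alkyne to the alkane under neutral conditions should leave the naphthalene, the aryl ethers and the carbinol C–O bond intact, so the (R) centre is carried through.

Step 4
Reactants: 5 (2R)-4-(4,5-dimethoxynaphthalen-1-yl)butan-2-ol; 6 cyclohexane-1,3-dione
Product: 7 3-{[(2R)-4-(4,5-dimethoxynaphthalen-1-yl)butan-2-yl]oxy}cyclohex-2-en-1-one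
Conditions: 6 (1.5 equiv), p-TsOH·H2O (5 mol %), toluene, reflux, azeotropic removal of water
Reagents that add atoms: none
Why: In this acid-catalysed condensation of an alcohol with a cyclic 1,3-dione to a vinylogous ester, the alcohol oxygen attacks the protonated dione, so the C2–O bond and the (R) configuration are retained.

Step 5
Reactants: 7 3-{[(2R)-4-(4,5-dimethoxynaphthalen-1-yl)butan-2-yl]oxy}cyclohex-2-en-1-one
Product: 9 (2R,4S)-4-(4,5-dimethoxynaphthalen-1-yl)-2-methyl-2,3,4,6,7,8-hexahydro-5H-chromen-5-one, via naphthylmethyl cation 8 (not isolated)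
Conditions: undivided cell, graphite anode, Pt cathode, constant current, 2.1 F/mol; n-Bu4NBF4 (0.1 M), 2,6-lutidine (2 equiv), dry CH2Cl2/(CF3)2CHOH 4:1, 5 mM in 7, 0 °C
Reagents that add atoms: none
Why: Proposed new method: the 1-alkyl-4,5-dimethoxynaphthalene is by far the most easily oxidised part of 7, so the anode takes one electron from it, lutidine removes a C4 proton, and a second electron transfer gives cation 8, whose charge is carried by the C4' methoxy oxygen (the O-methyl oxocarbenium form of a 1,4-naphthoquinone methide). C4a, the alpha carbon of the vinylogous ester and the only nucleophilic carbon within reach, adds to C4, loss of the C4a proton restores the conjugated enone, and the protons are reduced to H2 at the cathode. The closest known reaction types are the anodic and DDQ-mediated cross-dehydrogenative couplings of benzylic C–H bonds of electron-rich arenes with 1,3-dicarbonyl compounds and the oxidative C–H cleavage with cyclisation onto tethered enol derivatives, whereas a tethered 3-alkoxyenone has not been shown as the trap. The dihydropyran ring closes in a 6-(enolendo)-exo-trig mode, with the C4a=C8a bond inside the new ring and the C4–C1' unit outside it. In the chair-like transition state the C2 methyl group sits equatorial and the naphthyl group on trigonal C4 turns to the pseudoaxial side, away from the C5 carbonyl that flanks C4a, so the resident (R) centre at C2 should dictate (S) at C4, the 2,4-trans relationship. The step needs chemoselectivity against renewed oxidation of 9, which should come from the charge limit, the weakly nucleophilic fluorinated medium, and the poor overlap of the remaining C4–H bond with the peri-crowded naphthalene in 9.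

Step 6
Reactants: 9 (2R,4S)-4-(4,5-dimethoxynaphthalen-1-yl)-2-methyl-2,3,4,6,7,8-hexahydro-5H-chromen-5-one
Product: 11 (2R,4S)-4-(4,5-dimethoxynaphthalen-1-yl)-2-methyl-6-(phenylselanyl)-2,3,4,6,7,8-hexahydro-5H-chromen-5-one (C6 epimers), via lithium dienolate 10 (not isolated)
Conditions: LiN(i-Pr)2 (commercial solution, 1.1 equiv), THF, −78 °C; then PhSeCl (1.1 equiv), −78 °C
Reagents that add atoms: benzeneselenenyl chloride, Cl[Se]c1ccccc1; lithium diisopropylamide, [Li+].CC(C)[N-]C(C)C (its lithium enters dienolate 10 only, not 11)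
Why: Kinetic alpha' deprotonation of a vinylogous ester at C6 is followed by electrophilic selenenylation of the dienolate, C4–H is not acidic under these conditions, and the C6 configuration does not matter because it is lost in the next step.

Step 7
Reactants: 11 (2R,4S)-4-(4,5-dimethoxynaphthalen-1-yl)-2-methyl-6-(phenylselanyl)-2,3,4,6,7,8-hexahydro-5H-chromen-5-one
Product: 14 cladonaphchrom A [(2R,4S)-4-(4,5-dimethoxynaphthalen-1-yl)-2-methyl-3,4-dihydro-2H-chromen-5-ol], via selenoxide 12 (not isolated), via cyclohexadienone 13 (not isolated)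
Conditions: 30% aq H2O2 (3 equiv), pyridine (2 equiv), CH2Cl2, 0 °C to rt
Reagents that add atoms: hydrogen peroxide, OO (its oxygen enters selenoxide 12 and leaves again with the selenium, none of it stays in 14)
Why: Oxidation to the selenoxide and syn elimination introduce the C6=C7 double bond, and the resulting cyclohexa-2,5-dienone is the keto tautomer of the phenol, which should aromatise spontaneously without touching C2 or C4.

**Compound list**
1 | 1,8-dimethoxynaphthalene | COc1cccc2cccc(OC)c12 | starting material
2 | 1-bromo-4,5-dimethoxynaphthalene | COc1cccc2c(Br)ccc(OC)c12 | intermediate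
3 | (2R)-but-3-yn-2-ol | C[C@@H](O)C#C | starting material
4 | (2R)-4-(4,5-dimethoxynaphthalen-1-yl)but-3-yn-2-ol | C[C@@H](O)C#Cc1ccc(OC)c2c(OC)cccc12 | intermediate
5 | (2R)-4-(4,5-dimethoxynaphthalen-1-yl)butan-2-ol | C[C@@H](O)CCc1ccc(OC)c2c(OC)cccc12 | intermediate
6 | cyclohexane-1,3-dione | O=C1CCCC(=O)C1 | starting material
7 | 3-{[(2R)-4-(4,5-dimethoxynaphthalen-1-yl)butan-2-yl]oxy}cyclohex-2-en-1-one | C[C@H](CCc1ccc(OC)c2c(OC)cccc12)OC1=CC(=O)CCC1 | intermediate
8 | (3R)-1-(4,5-dimethoxynaphthalen-1-yl)-3-[(3-oxocyclohex-1-en-1-yl)oxy]butan-1-ylium | C[C@H](C[CH+]c1ccc(OC)c2c(OC)cccc12)OC1=CC(=O)CCC1 | intermediate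
9 | (2R,4S)-4-(4,5-dimethoxynaphthalen-1-yl)-2-methyl-2,3,4,6,7,8-hexahydro-5H-chromen-5-one | C[C@@H]1C[C@@H](c2ccc(OC)c3c(OC)cccc23)C2=C(O1)CCCC2=O | intermediate
10 | lithium (2R,4S)-4-(4,5-dimethoxynaphthalen-1-yl)-2-methyl-3,4,7,8-tetrahydro-2H-chromen-5-olate | [Li+].C[C@@H]1C[C@@H](c2ccc(OC)c3c(OC)cccc23)C2=C(O1)CCC=C2[O-] | intermediate
11 | (2R,4S)-4-(4,5-dimethoxynaphthalen-1-yl)-2-methyl-6-(phenylselanyl)-2,3,4,6,7,8-hexahydro-5H-chromen-5-one (C6 epimers) | C[C@@H]1C[C@@H](c2ccc(OC)c3c(OC)cccc23)C2=C(O1)CCC([Se]c4ccccc4)C2=O | intermediate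
12 | (2R,4S)-4-(4,5-dimethoxynaphthalen-1-yl)-2-methyl-6-(phenylseleninyl)-2,3,4,6,7,8-hexahydro-5H-chromen-5-one | C[C@@H]1C[C@@H](c2ccc(OC)c3c(OC)cccc23)C2=C(O1)CCC([Se](=O)c4ccccc4)C2=O | intermediate
13 | (2R,4S)-4-(4,5-dimethoxynaphthalen-1-yl)-2-methyl-2,3,4,8-tetrahydro-5H-chromen-5-one | C[C@@H]1C[C@@H](c2ccc(OC)c3c(OC)cccc23)C2=C(O1)CC=CC2=O | intermediate
14 | cladonaphchrom A, (2R,4S)-4-(4,5-dimethoxynaphthalen-1-yl)-2-methyl-3,4-dihydro-2H-chromen-5-ol | COc1cccc2c([C@@H]3C[C@@H](C)Oc4cccc(O)c43)ccc(OC)c12 | target

Total step count: 7. Longest linear sequence: 7 steps (from 1).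

**Steps most likely to fail**

**Step 5 (new method).**
- The naphthalene could dimerise oxidatively through its open C8' position.
- The cation could lose a C3 proton instead of closing the ring, or be captured by the fluorinated alcohol.
- The product could be oxidised again at C4.
- Facial selectivity at C4 could be poor.

The fallback gives up C–H oxidation and builds the C4 oxygen in from the start. It relies on the well-known acid-catalysed benzylation of cyclic 1,3-diones with secondary benzylic alcohols. It sets out from 2 and 6 and comes back at 9.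

Commercial methyl (R)-3-hydroxybutanoate would be silylated (TBSCl, imidazole, DMF) to methyl (3R)-3-[(tert-butyldimethylsilyl)oxy]butanoate F1. Reduction (i-Bu2AlH, CH2Cl2, −78 °C) would give (3R)-3-[(tert-butyldimethylsilyl)oxy]butanal F2. Bromine–lithium exchange on 2 (n-BuLi, THF, −78 °C) would give (4,5-dimethoxynaphthalen-1-yl)lithium F3. Its addition to F2 would give (3R)-3-[(tert-butyldimethylsilyl)oxy]-1-(4,5-dimethoxynaphthalen-1-yl)butan-1-ol F4, as carbinol epimers whose ratio is irrelevant. Treatment with n-Bu4NF would free (3R)-1-(4,5-dimethoxynaphthalen-1-yl)butane-1,3-diol F5.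

Warming F5 with 6 and catalytic Bi(OTf)3 or p-TsOH in 1,2-dichloroethane should ionise only the benzylic alcohol. The enol of 6 would be alkylated at its C2 to 2-[(3R)-1-(4,5-dimethoxynaphthalen-1-yl)-3-hydroxybutyl]cyclohexane-1,3-dione F6. The remaining secondary alcohol then condenses with a ring carbonyl and closes the dihydropyran of 9.

C4 is set here without a tether, so lower selectivity must be expected. Reversible ionisation of the C4–C4a bond under the acid should favour the trans isomer. Any remaining (2R,4R)-4-(4,5-dimethoxynaphthalen-1-yl)-2-methyl-2,3,4,6,7,8-hexahydro-5H-chromen-5-one F7 would be removed by chromatography.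

**Step 7.**
- Electrophilic selenium species set free in the elimination could add back to the electron-rich phenol or naphthalene.
- The fresh phenol could be over-oxidised.

The fallback replaces selenium by palladium-mediated dehydrogenation. It sets out from 9 and comes back at 13, and thereby at 14. Dienolate 10, generated from 9 with LiN(i-Pr)2 as in step 6, would be trapped with Me3SiCl. This gives (2R,4S)-4-(4,5-dimethoxynaphthalen-1-yl)-2-methyl-5-[(trimethylsilyl)oxy]-3,4,7,8-tetrahydro-2H-chromene F8. A Saegusa–Ito oxidation (Pd(OAc)2, MeCN, rt) would convert it by beta-hydride elimination into dienone 13, which tautomerises to 14.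

**Step 4.**
- Condensation of a hindered secondary alcohol used as the limiting partner could be slow and incomplete.
- The dione could self-condense.
- The acid could dehydrate the alcohol.

The fallback changes from acid-catalysed condensation to addition–elimination under basic conditions. It sets out from 5 and 6 and comes back at 7. Dione 6 would be converted with oxalyl chloride and catalytic DMF in CH2Cl2 into 3-chlorocyclohex-2-en-1-one F9. Alcohol 5 would be deprotonated (NaH, THF, 0 °C) to sodium (2R)-4-(4,5-dimethoxynaphthalen-1-yl)butan-2-olate F10. Conjugate addition of F10 to F9 with loss of chloride gives 7, and the configuration is retained because the C2–O bond is not touched.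

**Further compounds**
F1 | step 5 | methyl (3R)-3-[(tert-butyldimethylsilyl)oxy]butanoate | C[C@@H](O[Si](C)(C)C(C)(C)C)CC(=O)OC
F2 | step 5 | (3R)-3-[(tert-butyldimethylsilyl)oxy]butanal | C[C@@H](O[Si](C)(C)C(C)(C)C)CC=O
F3 | step 5 | (4,5-dimethoxynaphthalen-1-yl)lithium | [Li]c1ccc(OC)c2c(OC)cccc12
F4 | step 5 | (3R)-3-[(tert-butyldimethylsilyl)oxy]-1-(4,5-dimethoxynaphthalen-1-yl)butan-1-ol (C1 epimers) | C[C@@H](O[Si](C)(C)C(C)(C)C)CC(O)c1ccc(OC)c2c(OC)cccc12
F5 | step 5 | (3R)-1-(4,5-dimethoxynaphthalen-1-yl)butane-1,3-diol (C1 epimers) | C[C@@H](O)CC(O)c1ccc(OC)c2c(OC)cccc12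
F6 | step 5 | 2-[(3R)-1-(4,5-dimethoxynaphthalen-1-yl)-3-hydroxybutyl]cyclohexane-1,3-dione | C[C@@H](O)CC(c1ccc(OC)c2c(OC)cccc12)C1C(=O)CCCC1=O
F7 | step 5 | (2R,4R)-4-(4,5-dimethoxynaphthalen-1-yl)-2-methyl-2,3,4,6,7,8-hexahydro-5H-chromen-5-one | C[C@@H]1C[C@H](c2ccc(OC)c3c(OC)cccc23)C2=C(O1)CCCC2=O
F8 | step 7 | (2R,4S)-4-(4,5-dimethoxynaphthalen-1-yl)-2-methyl-5-[(trimethylsilyl)oxy]-3,4,7,8-tetrahydro-2H-chromene | C[C@@H]1C[C@@H](c2ccc(OC)c3c(OC)cccc23)C2=C(O1)CCC=C2O[Si](C)(C)C
F9 | step 4 | 3-chlorocyclohex-2-en-1-one | O=C1C=C(Cl)CCC1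
F10 | step 4 | sodium (2R)-4-(4,5-dimethoxynaphthalen-1-yl)butan-2-olate | [Na+].C[C@@H]([O-])CCc1ccc(OC)c2c(OC)cccc12
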